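The data are simulated with constants of no real substance.

A small charge of Z runs by steady feed (semi-batch operation, in the usual term) into a stirred flask of D and the catalyst E, and the five new flasks differ in how long the feed lasts.

| flask | Z | D | E | remark | time |
|---|---|---|---|---|---|
| south-east | 0.020 M (fed, over 0.80 d) | 4 mM | 0.67 mM | run made earlier; the fed solution adds 0.10 times the starting volume |  |
| east | 0.020 M (fed, over 0.80 d) | 4 mM | 1.5 mM | run made earlier; the fed solution adds 0.10 times the starting volume |  |
| north-east | 0.010 M (fed, over 0.80 d) | 4 mM | 1 mM | run made earlier; the fed solution adds 0.10 times the starting volume |  |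
| spring | 0.020 M (fed, over 0.80 d) | 4.00 mM | 1.0 mM | the fed solution adds 0.10 times the starting volume | 8.0 d |
| winter | 0.020 M (fed, over 1.5 d) | 4.00 mM | 1.0 mM | the fed solution adds 0.10 times the starting volume | 8.0 d |
| noon | 0.020 M (fed, over 3.0 d) | 4.00 mM | 1.0 mM | the fed solution adds 0.10 times the starting volume | 8.0 d |
| autumn | 0.020 M (fed, over 6.0 d) | 4.00 mM | 1.0 mM | the fed solution adds 0.10 times the starting volume | 8.0 d |
| summer | 0.020 M (fed, over 12 d) | 4.00 mM | 1.0 mM | the fed solution adds 0.10 times the starting volume | 8.0 d |

- south-east (time / d: X / %): 0.833: 17.7; 2.50: 31.1; 4.00: 31.8; 6.00: 34.2; 10.0: 34.0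
- east (time / d: X / %): 2.08: 47.7; 4.00: 48.4; 6.00: 45.3; 8.00: 45.2; 10.0: 43.9
- north-east (time / d: X / %): 0.833: 25.8; 2.50: 44.2; 4.00: 43.7; 6.00: 43.3; 10.0: 41.7

(readings scatter by 1 percentage point)

- amounts are per litre of the starting volume; all of the dose is in the solution fed
- percentages count the whole charge, also what has not yet gone in
- "hardly changes" means that all values lie within two and a half points (for a concentration: within two and a half percent of the largest)

- amount of X at the end, in percent of the Z charged for spring, winter, noon, autumn, summer, in this order
- the shape of the row from first to last (rises, then falls / hardly changes / falls, then rises / falls all the way / rises all the way)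

*How soon after the feed stops do the readings of X level off?*

Soon. In the north-east run the feed ends at 0.80 d, and X reads 44.2 % at 2.50 d and 43.7 % at 4.00 d, with a scatter of 1 percentage point. I call the gap from feed end to that first level reading the tail: 1.70 d. The readings lie too far apart to say it closer.

*That run had half the charge. Does the tail survive the full one?*

The east run, at the full charge, reads 47.7 % at 2.08 d and 48.4 % at 4.00 d, so there it does. But the south-east run, with E at 0.67 mM, still creeps from 31.1 % at 2.50 d to 34.2 % at 6.00 d. That is the weak spot, and the new flasks, with E at 1.0 mM, stand between those two runs in E.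

*What does the tail give you for the row?*

If it holds, a feed that is to finish working by 8.0 d has to stop a tail earlier. That gives the latest dosing time, the asked time less the tail: 6.30 d.

*Solve the two ends.*

In spring the whole charge is in with 7.20 d to spare, more than the tail. In summer only 66.7 % of the charge has gone in by 8.0 d, and the Z still outside has made no X. Joining the ends, my own reckoning puts the break in the row near the latest dosing time, with autumn under it and summer over it. It gives no heights below the break.

*And the forecast?*

It commits to 41 %, 41.5 %, 42 %, 42.5 % and 27 %, a shape of rises, then falls, and for the nearly level start of that row it argues that “dosing slowly gains little selectivity”.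

The flask gives 39.3 %, 42.2 %, 45.9 %, 49.3 % and 31.4 %, a shape of rises, then falls.

    Z + D → L (k = 5.15 M⁻¹ h⁻¹)
    G + E ⇌ Z + E, rate k2*[E]*[G] forward; the back reaction follows from the equilibrium constant (k = 2.31 M⁻¹ h⁻¹)
    X + E ⇌ G + E, rate k3*[E]*[X] forward; the back reaction follows from the equilibrium constant (K = 0.367, k = 223 M⁻¹ h⁻¹)
    2 Z → Q (k = 2.39 M⁻¹ h⁻¹)
    Z + E ⇌ X + E, rate k5*[Z]*[E] forward; the back reaction follows from the equilibrium constant (K = 13.8, k = 46.8 M⁻¹ h⁻¹)

From spring to autumn the Q at the end, counted with both its Z, goes from 28.6 % to 13.4 % of the Z charged. The row turns at a dosing time of 6.6 d, later than the latest dosing time of 6.30 d. Autumn's feed stops 2.00 d before the end, more than the tail, and its Z falls from 12.1 % at 6.00 d to 3.53 % at 8.00 d. Summer, past the latest dosing time, is still feeding at 8.0 d and holds 6.69 % of the charge as Z.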